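**Retrosynthetic overview**

1. Locants follow the target: C1 carries C7H2O, C2 is the alkene CH, C3–C6 carry O3–O6. The plan rests on one feature of the single carbocycle: O3 and O6 are para to each other with C7 ortho to O6 (the pattern of 2-(hydroxymethyl)hydroquinone), and O4–H/O5–Bz are trans, i.e. a C4–C5 oxirane opened at C5.
2. 13 ⇐ 12 (Luche reduction of C3=O) ⇐ 11 (hydrolysis of the C3 ketal) ⇐ 10 (C6=O reduced by hydride delivered from O4) ⇐ 8 (benzoate SN2 at C5 of the oxirane).
3. 8 ⇐ 6 (O7 silyl exchanged for benzoyl) ⇐ 4 by catalytic asymmetric nucleophilic epoxidation of C4=C5 of a flat quinone monoketal. O7 is carried as a silyl ether through this step, because an O7 ester would be an allylic leaving group open to SN2' attack by peroxide and to hydroxide.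
4. 4 ⇐ 3 (silylation) ⇐ 2 (anodic dearomatisation in methanol) ⇐ 1 (NaBH4).
5. Ring order: the six-membered carbocycle comes intact from the arene; the oxirane (C4, C5, O) is the only ring made (step 4) and is opened in step 7, after which C4 and C5 steer C6 and then C3.

Key step: step 4

Assumption: of the pseudoenantiomeric cinchonidine- and cinchonine-derived salts, whichever gives the (1R,6S) oxirane is chosen.

**Route**

Step 1
Reactants: 1 aldehyde 2-hydroxy-5-methoxybenzaldehyde
Product: 2 diol 2-(hydroxymethyl)-4-methoxyphenol
Conditions: NaBH4, MeOH, 0 °C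
Reagents that add atoms: none
Why: Borohydride reduction of an aryl aldehyde to the benzylic alcohol is routine and leaves the phenol and the aryl methyl ether untouched; no stereocentre is formed.

Step 2
Reactants: 2 diol 2-(hydroxymethyl)-4-methoxyphenol
Product: 3 quinone monoketal 2-(hydroxymethyl)-4,4-dimethoxycyclohexa-2,5-dien-1-one
Conditions: graphite anode, Pt cathode, LiClO4, MeOH, undivided cell, constant current, 0 °C
Reagents that add atoms: methanol, CO
Why: Anodic oxidative dearomatisation of a para-methoxyphenol gives a phenoxonium ion that methanol traps at the methoxy-bearing para carbon, and the phenol should be oxidised well before the benzylic alcohol.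

Step 3
Reactants: 3 quinone monoketal 2-(hydroxymethyl)-4,4-dimethoxycyclohexa-2,5-dien-1-one
Product: 4 silyl ether 2-({[tert-butyl(dimethyl)silyl]oxy}methyl)-4,4-dimethoxycyclohexa-2,5-dien-1-one
Conditions: TBSCl, imidazole, CH2Cl2, 0 °C to rt
Reagents that add atoms: tert-butyldimethylsilyl chloride, CC(C)(C)[Si](C)(C)Cl
Why: Silylation of a primary allylic alcohol with imidazole is reliable, the near-neutral medium spares the ketal, and the silyl ether is inert to hydroxide and cannot leave in an SN2' sense in step 4.

Step 4
Reactants: 4 silyl ether 2-({[tert-butyl(dimethyl)silyl]oxy}methyl)-4,4-dimethoxycyclohexa-2,5-dien-1-one; 5 tert-butyl hydroperoxide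
Product: 6 epoxy ketone (1R,6S)-3-({[tert-butyl(dimethyl)silyl]oxy}methyl)-5,5-dimethoxy-7-oxabicyclo[4.1.0]hept-3-en-2-one (oxirane on C4–C5 of the target, ketone at C6, ketal at C3)
Conditions: tBuOOH, N-benzylcinchonidinium or N-benzylcinchoninium chloride (10 mol%, the one that delivers 6), aq NaOH (0.1 M), toluene, 0 °C
Reagents that add atoms: tert-butyl hydroperoxide (5), CC(C)(C)OO
Why: The hydroperoxide is deprotonated at the interface and carried into toluene as an ion pair with the chiral ammonium cation; the peroxide anion adds to C4, the β-carbon of the C6(=O)–C5=C4 enone, forming the C4–O bond, and the enolate then attacks the proximal peroxide oxygen through C5, expelling tert-butoxide and forming the C5–O bond. The closest known reaction type is the Weitz–Scheffer epoxidation of quinone monoketals and other cyclic enones under cinchona-derived phase-transfer catalysis. The oxirane closes in a 3-exo-tet mode on the O–O bond. C4 is set by the enantiotopic face of the flat dienone that the ion pair presents to the peroxide, and C5 follows because the three-membered ring can only close on the face that already carries the C4 oxygen. The step needs chemoselectivity for C4=C5 over C1=C2, which the substrate secures because the C1=C2 enone carries the α-substituent CH2OSi (less electrophilic, more hindered, and no leaving group for an SN2' exit), and it needs enantioface selectivity, which rests on the catalyst alone.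

Step 5
Reactants: 6 epoxy ketone (1R,6S)-3-({[tert-butyl(dimethyl)silyl]oxy}methyl)-5,5-dimethoxy-7-oxabicyclo[4.1.0]hept-3-en-2-one
Product: 7 alcohol (1R,6S)-3-(hydroxymethyl)-5,5-dimethoxy-7-oxabicyclo[4.1.0]hept-3-en-2-one
Conditions: Et3N·3HF, THF, rt
Reagents that add atoms: none
Why: Fluoride-mediated desilylation of a primary silyl ether with this near-neutral reagent should spare the epoxy ketone and the ketal, which a basic fluoride source could damage.

Step 6
Reactants: 7 alcohol (1R,6S)-3-(hydroxymethyl)-5,5-dimethoxy-7-oxabicyclo[4.1.0]hept-3-en-2-one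
Product: 8 benzoate [(1R,6S)-5,5-dimethoxy-2-oxo-7-oxabicyclo[4.1.0]hept-3-en-3-yl]methyl benzoate
Conditions: BzCl, pyridine, CH2Cl2, 0 °C
Reagents that add atoms: benzoyl chloride, O=C(Cl)c1ccccc1
Why: Acylation of the primary alcohol with an acid chloride in pyridine installs the O7 benzoate of the target without touching the oxirane, the enone or the ketal.

Step 7
Reactants: 8 benzoate [(1R,6S)-5,5-dimethoxy-2-oxo-7-oxabicyclo[4.1.0]hept-3-en-3-yl]methyl benzoate; 9 benzoic acid
Product: 10 hydroxy ketone [(4S,5S)-5-(benzoyloxy)-4-hydroxy-3,3-dimethoxy-6-oxocyclohex-1-en-1-yl]methyl benzoate (target locants)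
Conditions: PhCO2H (3 equiv), PhCO2Cs (cat.), DMF, 50 °C
Reagents that add atoms: benzoic acid (9), OC(=O)c1ccccc1
Why: Nucleophilic SN2 opening of the oxirane by carboxylate, buffered by excess acid, should occur at C5 (α to the C6 carbonyl) rather than at C4 (neopentyl-like and deactivated by the C3 ketal), and backside attack inverts C5 while the C4–O bond is untouched, giving the trans C4 hydroxyl/C5 benzoate.

Step 8
Reactants: 10 hydroxy ketone [(4S,5S)-5-(benzoyloxy)-4-hydroxy-3,3-dimethoxy-6-oxocyclohex-1-en-1-yl]methyl benzoate
Product: 11 diol [(4S,5R,6R)-5-(benzoyloxy)-4,6-dihydroxy-3,3-dimethoxycyclohex-1-en-1-yl]methyl benzoate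
Conditions: Me4NBH(OAc)3, MeCN–AcOH (1:1), −20 °C
Reagents that add atoms: none
Why: Hydroxyl-directed (Evans–Saksena) reduction: the C4 hydroxyl binds boron and delivers hydride to C6 on its own face, so the new C6 hydroxyl is anti to O4 and cis to the C5 benzoate, while the acidic cold medium disfavours enolisation at C5 and ester migration.

Step 9
Reactants: 11 diol [(4S,5R,6R)-5-(benzoyloxy)-4,6-dihydroxy-3,3-dimethoxycyclohex-1-en-1-yl]methyl benzoate
Product: 12 enone [(4S,5R,6R)-5-(benzoyloxy)-4,6-dihydroxy-3-oxocyclohex-1-en-1-yl]methyl benzoate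
Conditions: CF3CO2H–H2O (9:1), CH2Cl2, 0 °C
Reagents that add atoms: water, O
Why: Acid-catalysed hydrolysis of the allylic dimethyl ketal is driven by formation of the conjugated C3 enone and is mild enough to leave both benzoates, the allylic C6 alcohol and the C4–C6 stereocentres unchanged.

Step 10
Reactants: 12 enone [(4S,5R,6R)-5-(benzoyloxy)-4,6-dihydroxy-3-oxocyclohex-1-en-1-yl]methyl benzoate
Product: 13 target [(3S,4R,5R,6R)-5-(benzoyloxy)-3,4,6-trihydroxycyclohex-1-en-1-yl]methyl benzoate
Conditions: NaBH4, CeCl3·7H2O, MeOH, −78 °C
Reagents that add atoms: none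
Why: Luche 1,2-reduction: in the half-chair with O4 and O5 equatorial, hydride should attack C3 axially on the O4 face, away from the C5 benzoate and the C6 hydroxyl, so the new hydroxyl is pseudoequatorial and trans to O4; the cold, base-free medium avoids β-elimination of benzoate.

**Compound list**

1 | 2-hydroxy-5-methoxybenzaldehyde | COc1ccc(O)c(C=O)c1 | starting material
2 | 2-(hydroxymethyl)-4-methoxyphenol | COc1ccc(O)c(CO)c1 | intermediate
3 | 2-(hydroxymethyl)-4,4-dimethoxycyclohexa-2,5-dien-1-one | O=C1C(CO)=CC(OC)(OC)C=C1 | intermediate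
4 | 2-({[tert-butyl(dimethyl)silyl]oxy}methyl)-4,4-dimethoxycyclohexa-2,5-dien-1-one | O=C1C(CO[Si](C)(C)C(C)(C)C)=CC(OC)(OC)C=C1 | intermediate
5 | tert-butyl hydroperoxide | CC(C)(C)OO | starting material
6 | (1R,6S)-3-({[tert-butyl(dimethyl)silyl]oxy}methyl)-5,5-dimethoxy-7-oxabicyclo[4.1.0]hept-3-en-2-one | CC(C)(C)[Si](C)(C)OCC1=CC(OC)(OC)[C@H]2O[C@H]2C1=O | intermediate
7 | (1R,6S)-3-(hydroxymethyl)-5,5-dimethoxy-7-oxabicyclo[4.1.0]hept-3-en-2-one | OCC1=CC(OC)(OC)[C@H]2O[C@H]2C1=O | intermediate
8 | [(1R,6S)-5,5-dimethoxy-2-oxo-7-oxabicyclo[4.1.0]hept-3-en-3-yl]methyl benzoate | O=C(OCC1=CC(OC)(OC)[C@H]2O[C@H]2C1=O)c1ccccc1 | intermediate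
9 | benzoic acid | OC(=O)c1ccccc1 | starting material
10 | [(4S,5S)-5-(benzoyloxy)-4-hydroxy-3,3-dimethoxy-6-oxocyclohex-1-en-1-yl]methyl benzoate | O=C(OCC1=CC(OC)(OC)[C@@H](O)[C@H](OC(=O)c2ccccc2)C1=O)c1ccccc1 | intermediate
11 | [(4S,5R,6R)-5-(benzoyloxy)-4,6-dihydroxy-3,3-dimethoxycyclohex-1-en-1-yl]methyl benzoate | O=C(OCC1=CC(OC)(OC)[C@@H](O)[C@H](OC(=O)c2ccccc2)[C@@H]1O)c1ccccc1 | intermediate
12 | [(4S,5R,6R)-5-(benzoyloxy)-4,6-dihydroxy-3-oxocyclohex-1-en-1-yl]methyl benzoate | O=C(OCC1=CC(=O)[C@@H](O)[C@H](OC(=O)c2ccccc2)[C@@H]1O)c1ccccc1 | intermediate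
13 | [(3S,4R,5R,6R)-5-(benzoyloxy)-3,4,6-trihydroxycyclohex-1-en-1-yl]methyl benzoate | O=C(OCC1=C[C@H](O)[C@@H](O)[C@H](OC(=O)c2ccccc2)[C@@H]1O)c1ccccc1 | target

**Step count and risks**

Total step count: 10. Longest linear sequence: 10 steps (1 to 13).

Steps most likely to fail:

Step 4. The ion pair may discriminate poorly between the two faces of C4, since cis-enones of this kind are demanding substrates for phase-transfer epoxidation. Hydroxide may also compete with the peroxide and attack silicon or the dienone. The fallback hands stereocontrol from the catalyst to a stoichiometric chiral reagent anchored on the substrate. The free alcohol 3 would be treated with trityl hydroperoxide, NaN(SiMe3)2 and diisopropyl tartrate in toluene at −50 °C (tartrate-mediated nucleophilic epoxidation). The C7 alkoxide holds the dienone in the sodium tartrate–peroxide aggregate, no aqueous hydroxide is present, and the tartrate enantiomer is chosen for the (1R,6S) oxirane. This sets out from 3 and returns to the route at 7, so steps 3 and 5 are then not needed; no compound outside the list is made.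

Step 7. Benzoate may act as a base instead of a nucleophile. Enolisation at C5 of the product would epimerise that centre or expel the C4 hydroxyl, after which loss of methanol aromatises the ring. The opening may also be slow at a carbon flanked by two oxygenated neighbours. The fallback takes the ketone out of play during the opening. Epoxy ketone 8 would be reduced (NaBH4, CeCl3·7H2O, MeOH, −78 °C, hydride expected on the face away from the oxirane oxygen) to the epoxy alcohol [(1S,2S,6S)-2-hydroxy-5,5-dimethoxy-7-oxabicyclo[4.1.0]hept-3-en-3-yl]methyl benzoate F1. With no acidic hydrogen at C5, this can be heated with PhCO2Cs and PhCO2H in DMF (80 °C), attack again going to C5 because C4 stays shielded by the ketal, to give [(4S,5R,6S)-5-(benzoyloxy)-4,6-dihydroxy-3,3-dimethoxycyclohex-1-en-1-yl]methyl benzoate F2. MnO2 in CH2Cl2 would then oxidise only the allylic C6 hydroxyl. This sets out from 8 and returns to the route at 10 under neutral conditions. The configuration at C6 on the way is immaterial, because that centre is re-oxidised and set afresh in step 8.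

Step 10. If the half-chair with O4 and O5 axial is populated, hydride may enter C3 anti to the C4–O bond and give the C3 epimer; the enone may also lose benzoate from C5 if the medium turns basic. The fallback replaces conformational control by a directing group. Enone 12 would be reduced with Me4NBH(OAc)3 in MeCN–AcOH at −20 °C. The C4 hydroxyl binds boron and hydride can reach C3 only on the O4 face (hydroxyl-directed reduction), which gives the 3,4-trans diol in a medium that stays acidic. This sets out from 12 and returns at 13; no new compound is made.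

**Further compounds**

F0 | step 4 | none | none
F1 | step 7 | [(1S,2S,6S)-2-hydroxy-5,5-dimethoxy-7-oxabicyclo[4.1.0]hept-3-en-3-yl]methyl benzoate | O=C(OCC1=CC(OC)(OC)[C@H]2O[C@H]2[C@H]1O)c1ccccc1
F2 | step 7 | [(4S,5R,6S)-5-(benzoyloxy)-4,6-dihydroxy-3,3-dimethoxycyclohex-1-en-1-yl]methyl benzoate | O=C(OCC1=CC(OC)(OC)[C@@H](O)[C@H](OC(=O)c2ccccc2)[C@H]1O)c1ccccc1
F0 | step 10 | none | none
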